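## Retrosynthetic overview

1. The target 31 ⇐ its 16-ene analogue 30 (exocyclic C16=C17 in place of the C16 carbinol) by hydration of C16=C17 with the hydroxyl entering on the exo face; the 3β-hydroxyl ⇐ C3 ketone 27 by equatorial hydride delivery.
2. Enabling feature: in ring A the quaternary C4 lies between the C19 lactone carbonyl and the C3 carbinol (Claisen retron across C3–C4), and C5, β to C19, is bonded in ring B to C6, the carbon α to the C7 carboxyl (Michael retron across C5–C6); one lactone enolate at C4 serves both.
3. Key disconnection: C3–C4 and C5–C6 together, opening ring A (with the 19,10-lactone bridge) and ring B to butenolide 24, which carries an N-methoxy-N-methylamide arm (C1–C3) on C10 and a tert-butyl acetate arm (C6–C7) on C8 of the C/D bicycle.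
4. Butenolide ⇐ ring-closing metathesis; C10 ⇐ Felkin–Anh addition to a vinyl ketone; C6 ⇐ Arndt–Eistert homologation; ring D ⇐ 5-exo vinyl-radical cyclisation (C13–C16); quaternary C8 ⇐ enolate alkylation.
5. Ring C and the absolute configuration ⇐ alkaloid-mediated desymmetrisation of cis-cyclohex-4-ene-1,2-dicarboxylic anhydride; rings are formed in the order C, D, butenolide (the later lactone), then B and A in one operation.

Key step: step 13

Remark: gibberellane numbering of the target (C1–C19) is used for the atoms of all intermediates, and 3β is the usual descriptor of this family (3-hydroxyl cis to the C18 methyl, anti to the lactone bridge).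
Remark: quinidine is assumed to open anhydride 1 in the sense that gives the (1R,2S) half-ester 3; if the sense is the opposite, quinine is used instead.

## Route

Step 1
Reactants: 1 cis-cyclohex-4-ene-1,2-dicarboxylic anhydride; 2 allyl alcohol
Product: 3 (1R,2S)-2-[(allyloxy)carbonyl]cyclohex-4-ene-1-carboxylic acid
Conditions: quinidine (1.1 equiv), toluene, −55 °C; aq. HCl wash
Reagents that add atoms: none
Why: Cinchona alkaloid-mediated enantioselective alcoholysis (desymmetrisation) of the meso anhydride, in which the alkaloid differentiates the two enantiotopic carbonyl groups and so fixes the absolute configuration of C9 and of the cis-related C8.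

Step 2
Reactants: 3 half-ester; 4 2,3-dibromopropene
Product: 5 (1R,2R)-2-[(allyloxy)carbonyl]-2-(2-bromoallyl)cyclohex-4-ene-1-carboxylic acid
Conditions: LiN(i-Pr)2 (2.2 equiv), THF, −78 °C; then 4, −78 → −20 °C; aq. HCl
Reagents that add atoms: none
Why: C-Alkylation of the carboxylate–ester enolate dianion, in which the allylic bromide should react at C8 on the face opposite to the neighbouring C9 carboxylate, setting the quaternary centre C8 with C15 trans to C10 and the ester cis to it.

Step 3
Reactants: 5 alkylated acid; 6 N,O-dimethylhydroxylamine hydrochloride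
Product: 8 allyl 1-(2-bromoallyl)-6-[methoxy(methyl)carbamoyl]cyclohex-3-ene-1-carboxylate, via acid chloride 7 (not isolated)
Conditions: (COCl)2, DMF (cat.), CH2Cl2, 0 °C → rt; then 6, pyridine, CH2Cl2, 0 °C
Reagents that add atoms: none
Why: Amide formation through the acid chloride (Weinreb amide synthesis) stores C10 at the acyl level in a form that cannot epimerise C9 and touches no stereocentre.

Step 4
Reactants: 8 bromoallyl amide
Product: 9 allyl 2-[methoxy(methyl)carbamoyl]-6-methylidenebicyclo[3.2.1]octane-1-carboxylate
Conditions: Bu3SnH (1.3 equiv), AIBN (cat.), benzene (0.05 M), 80 °C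
Reagents that add atoms: none
Why: 5-exo-trig cyclisation of the C16 vinyl radical onto C13 of the ring alkene (vinyl radical cyclisation) should close ring D before the radical can rearrange, and C13 is fixed because the two-carbon bridge can span C8 and C13 on one face only.

Step 5
Reactants: 9 bicyclic allyl ester
Product: 10 2-[methoxy(methyl)carbamoyl]-6-methylidenebicyclo[3.2.1]octane-1-carboxylic acid
Conditions: Pd(PPh3)4 (5 mol%), morpholine, THF, rt
Reagents that add atoms: none
Why: Tsuji–Trost deallylation through a π-allylpalladium complex frees the hindered C8 carboxylic acid under neutral conditions that leave the amide and the exocyclic alkene alone.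

Step 6
Reactants: 10 bicyclic acid
Product: 12 1-(2-diazoacetyl)-N-methoxy-N-methyl-6-methylidenebicyclo[3.2.1]octane-2-carboxamide, via acid chloride 11 (not isolated)
Conditions: (COCl)2, DMF (cat.), CH2Cl2, 0 °C; then CH2N2 (excess), Et2O, 0 °C
Reagents that add atoms: diazomethane C=[N+]=[N-]
Why: First half of the Arndt–Eistert homologation, acylation of diazomethane by the acid chloride, brings in C6 without touching a stereocentre.

Step 7
Reactants: 12 diazoketone
Product: 14 tert-butyl 2-{2-[methoxy(methyl)carbamoyl]-6-methylidenebicyclo[3.2.1]octan-1-yl}acetate, via ketene 13 (not isolated)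
Conditions: PhCO2Ag (0.1 equiv), Et3N, t-BuOH, 70 °C
Reagents that add atoms: tert-butanol CC(C)(C)O
Why: Wolff rearrangement with retention at the migrating C8 gives ketene 13, which tert-butanol traps as the tert-butyl ester, chosen because it resists Grignard reagents and the C10 alkoxide of step 9.

Step 8
Reactants: 14 amide ester; 15 vinylmagnesium bromide
Product: 16 tert-butyl 2-(2-acryloyl-6-methylidenebicyclo[3.2.1]octan-1-yl)acetate
Conditions: CH2=CHMgBr (2.5 equiv), THF, −78 → 0 °C; poured into cold 1 M HCl
Reagents that add atoms: none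
Why: Weinreb ketone synthesis, in which the chelated tetrahedral adduct prevents a second addition and the tert-butyl ester is not attacked, installs C5 as the vinyl group of a ketone at C10.

Step 9
Reactants: 16 vinyl ketone; 17 [2-(1,3-dioxolan-2-yl)ethyl]magnesium bromide; 18 methacryloyl chloride
Product: 20 tert-butyl 2-{2-[5-(1,3-dioxolan-2-yl)-3-(methacryloyloxy)pent-1-en-3-yl]-6-methylidenebicyclo[3.2.1]octan-1-yl}acetate, via magnesium alkoxide 19 (not isolated)
Conditions: 17 (2 equiv), CeCl3 (2 equiv), THF, −78 °C; then 18 (3 equiv), −78 → 0 °C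
Reagents that add atoms: none
Why: Felkin–Anh 1,2-addition of the organocerium reagent, anti to the quaternary C8 on C9 with the vinyl group next to the small H9, should set C10 with O10 and C1 placed as in the target, and the tertiary alkoxide is then esterified in the same flask.

Step 10
Reactants: 20 methacrylate
Product: 21 tert-butyl 2-{2-[2-[2-(1,3-dioxolan-2-yl)ethyl]-4-methyl-5-oxo-2,5-dihydrofuran-2-yl]-6-methylidenebicyclo[3.2.1]octan-1-yl}acetate
Conditions: second-generation Grubbs catalyst (10 mol%), toluene, 80 °C
Reagents that add atoms: none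
Why: Ring-closing metathesis of the methacrylate with the C10 vinyl group gives the α-methylbutenolide (C19, C4, C18, C5), the hindered 1,1-disubstituted C16=C17 being expected to stay a spectator.

Step 11
Reactants: 21 butenolide acetal
Product: 23 3-{2-[1-(2-tert-butoxy-2-oxoethyl)-6-methylidenebicyclo[3.2.1]octan-2-yl]-4-methyl-5-oxo-2,5-dihydrofuran-2-yl}propanoic acid, via aldehyde 22 (not isolated)
Conditions: 1 M HCl, THF, rt; then NaH2PO4, t-BuOH, 2-methyl-2-butene, NaClO2, H2O, 0 °C → rt
Reagents that add atoms: water O; sodium chlorite [Na+].[O-]Cl=O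
Why: Acid hydrolysis of the dioxolane followed in the same flask by Pinnick oxidation, with 2-methyl-2-butene as chlorine scavenger to protect the exocyclic alkene, raises C3 to the acid level without touching a stereocentre.

Step 12
Reactants: 23 butenolide acid; 6 N,O-dimethylhydroxylamine hydrochloride
Product: 24 tert-butyl 2-{2-[2-{3-[methoxy(methyl)amino]-3-oxopropyl}-4-methyl-5-oxo-2,5-dihydrofuran-2-yl]-6-methylidenebicyclo[3.2.1]octan-1-yl}acetate
Conditions: EDC·HCl, HOBt (cat.), i-Pr2NEt, CH2Cl2, rt
Reagents that add atoms: none
Why: Carbodiimide-mediated amide coupling turns C3 into an N-methoxy-N-methylamide, an acyl acceptor whose α-hydrogens are less acidic than those of any ester or lactone in the molecule.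

Step 13
Reactants: 24 butenolide amide
Product: 27 pentacyclic C3 ketone tert-butyl ester, via lithium lactone enolate 25 (not isolated), via lithium hemiaminal alkoxide 26 (not isolated)
Conditions: LiN(SiMe3)2 (1.3 equiv), THF, −78 → 0 °C; sat. aq. NH4Cl
Reagents that add atoms: none
Why: LiN(SiMe3)2 deprotonates C6 (α to the tert-butyl ester, the most acidic C–H, since the butenolide has no γ-hydrogen and the amide α-hydrogens are less acidic), the ester enolate adds to C5 of the butenolide (intramolecular Michael addition), and the lactone enolate 25 thus formed at C4 attacks the amide carbonyl C3 (Claisen or Dieckmann-type acylation), the chelated adduct 26 releasing the C3 ketone only on work-up. The closest known reaction type is the tandem Michael–Claisen (Michael–Dieckmann) annulation, in which the enolate born in a conjugate addition is trapped by an ester or amide carbonyl. Ring B closes 5-exo-trig at C5 and ring A closes 6-(enolexo)-exo-trig at C3, which completes the bridged 19,10-lactone bicycle. C5 is fixed by the tether, because C6 can reach only the butenolide face that carries C9 and the lactone and ring B must be cis-fused; C4 is fixed likewise, because C3 arrives from the face that carries C1 and leaves C18 on the other; C6 is set by the approach in which the tert-butoxycarbonyl group points away from the butenolide, placing C7 trans to C4, which is also the more stable arrangement. The step needs conjugate rather than carbonyl addition of the ester enolate and closure of ring A faster than proton transfer or retro-Michael reaction: the five-membered transition state for attack at C5 (against six-membered for attack at C19), the absence of any C–H more acidic than that of the lactone being formed, and the inertness of adduct 26 toward reversal or a second addition should secure this.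

Step 14
Reactants: 27 pentacyclic C3 ketone tert-butyl ester
Product: 28 3β-hydroxy 16-ene tert-butyl ester
Conditions: K[HB(s-Bu)3] (1.2 equiv), THF, −78 °C; sat. aq. NH4Cl
Reagents that add atoms: none
Why: Hydride delivery from the bulky trialkylborohydride along the equatorial trajectory, away from the axial hydrogens on C1 and C5 on the β-face as in the reduction of 4,4-disubstituted cyclohexanones to axial alcohols, should give the axial 3β-hydroxyl.

Step 15
Reactants: 28 3β-hydroxy 16-ene tert-butyl ester
Product: 30 3β-hydroxy 16-ene acid, via bis(trimethylsilyl) derivative 29 (not isolated)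
Conditions: Me3SiOTf (3 equiv), 2,6-lutidine, CH2Cl2, 0 °C; then aq. citric acid, MeOH, rt
Reagents that add atoms: none
Why: Silyl triflate-mediated cleavage of the tert-butyl ester with loss of isobutene, under buffered non-protic conditions that spare the exocyclic alkene and the lactone, gives the free C7 acid after hydrolysis of the transient silyl ether and silyl ester 29.

Step 16
Reactants: 30 3β-hydroxy 16-ene acid
Product: 31 target gibberellin (16-hydroxy-16-methyl compound)
Conditions: Co(acac)2 (20 mol%), PhSiH3 (2.5 equiv), O2 (1 atm), i-PrOH/THF, rt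
Reagents that add atoms: dioxygen O=O
Why: Mukaiyama hydration, in which hydrogen-atom transfer from a cobalt hydride to C17 gives the tertiary C16 radical that O2 should trap on the exo face (the side of the one-carbon bridge C14, away from the axial hydrogens of ring C), places the hydroxyl exo and the new methyl endo as in the target after in situ reduction of the peroxide by the silane.

## Compound list

1 | cis-cyclohex-4-ene-1,2-dicarboxylic anhydride (meso) | O=C1[C@@H]2CC=CC[C@@H]2C(=O)O1 | starting material
2 | allyl alcohol | C=CCO | starting material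
3 | (1R,2S)-2-[(allyloxy)carbonyl]cyclohex-4-ene-1-carboxylic acid | O=C(O)[C@@H]1CC=CC[C@@H]1C(=O)OCC=C | intermediate
4 | 2,3-dibromopropene | C=C(Br)CBr | starting material
5 | (1R,2R)-2-[(allyloxy)carbonyl]-2-(2-bromoallyl)cyclohex-4-ene-1-carboxylic acid (acid cis to the ester, trans to the bromoallyl group) | O=C(O)[C@@H]1CC=CC[C@]1(CC(Br)=C)C(=O)OCC=C | intermediate
6 | N,O-dimethylhydroxylamine hydrochloride | CNOC.Cl | starting material
7 | acid chloride of 5 (not isolated) | O=C(Cl)[C@@H]1CC=CC[C@]1(CC(Br)=C)C(=O)OCC=C | intermediate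
8 | allyl 1-(2-bromoallyl)-6-[methoxy(methyl)carbamoyl]cyclohex-3-ene-1-carboxylate (amide cis to the ester) | CON(C)C(=O)[C@@H]1CC=CC[C@]1(CC(Br)=C)C(=O)OCC=C | intermediate
9 | allyl 2-[methoxy(methyl)carbamoyl]-6-methylidenebicyclo[3.2.1]octane-1-carboxylate (C/D bicycle; H9 on the side of the C15–C16 bridge) | CON(C)C(=O)[C@@H]1CC[C@@H]2C[C@]1(CC2=C)C(=O)OCC=C | intermediate
10 | 2-[methoxy(methyl)carbamoyl]-6-methylidenebicyclo[3.2.1]octane-1-carboxylic acid | CON(C)C(=O)[C@@H]1CC[C@@H]2C[C@]1(CC2=C)C(=O)O | intermediate
11 | acid chloride of 10 (not isolated) | CON(C)C(=O)[C@@H]1CC[C@@H]2C[C@]1(CC2=C)C(=O)Cl | intermediate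
12 | 1-(2-diazoacetyl)-N-methoxy-N-methyl-6-methylidenebicyclo[3.2.1]octane-2-carboxamide | CON(C)C(=O)[C@@H]1CC[C@@H]2C[C@]1(CC2=C)C(=O)C=[N+]=[N-] | intermediate
13 | ketene from 12 (not isolated) | CON(C)C(=O)[C@@H]1CC[C@@H]2C[C@]1(CC2=C)C=C=O | intermediate
14 | tert-butyl 2-{2-[methoxy(methyl)carbamoyl]-6-methylidenebicyclo[3.2.1]octan-1-yl}acetate | CON(C)C(=O)[C@@H]1CC[C@@H]2C[C@]1(CC2=C)CC(=O)OC(C)(C)C | intermediate
15 | vinylmagnesium bromide | C=C[Mg]Br | starting material
16 | tert-butyl 2-(2-acryloyl-6-methylidenebicyclo[3.2.1]octan-1-yl)acetate | C=CC(=O)[C@@H]1CC[C@@H]2C[C@]1(CC2=C)CC(=O)OC(C)(C)C | intermediate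
17 | [2-(1,3-dioxolan-2-yl)ethyl]magnesium bromide | Br[Mg]CCC1OCCO1 | starting material
18 | methacryloyl chloride | C=C(C)C(=O)Cl | starting material
19 | bromomagnesium alkoxide of the C10 tertiary carbinol (not isolated) | C=C[C@@](O[Mg]Br)(CCC1OCCO1)[C@@H]1CC[C@@H]2C[C@]1(CC2=C)CC(=O)OC(C)(C)C | intermediate
20 | methacrylate of the C10 tertiary carbinol bearing vinyl (C5), the dioxolanylethyl arm (C1–C3) and the C/D bicycle | C=C(C)C(=O)O[C@](C=C)(CCC1OCCO1)[C@@H]1CC[C@@H]2C[C@]1(CC2=C)CC(=O)OC(C)(C)C | intermediate
21 | butenolide acetal: tert-butyl 2-{2-[2-[2-(1,3-dioxolan-2-yl)ethyl]-4-methyl-5-oxo-2,5-dihydrofuran-2-yl]-6-methylidenebicyclo[3.2.1]octan-1-yl}acetate | CC1=C[C@@](CCC2OCCO2)([C@@H]2CC[C@@H]3C[C@]2(CC3=C)CC(=O)OC(C)(C)C)OC1=O | intermediate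
22 | butenolide aldehyde (not isolated) | CC1=C[C@@](CCC=O)([C@@H]2CC[C@@H]3C[C@]2(CC3=C)CC(=O)OC(C)(C)C)OC1=O | intermediate
23 | butenolide acid: 3-{2-[1-(2-tert-butoxy-2-oxoethyl)-6-methylidenebicyclo[3.2.1]octan-2-yl]-4-methyl-5-oxo-2,5-dihydrofuran-2-yl}propanoic acid | CC1=C[C@@](CCC(=O)O)([C@@H]2CC[C@@H]3C[C@]2(CC3=C)CC(=O)OC(C)(C)C)OC1=O | intermediate
24 | butenolide N-methoxy-N-methylamide (cyclisation precursor) | CC1=C[C@@](CCC(=O)N(C)OC)([C@@H]2CC[C@@H]3C[C@]2(CC3=C)CC(=O)OC(C)(C)C)OC1=O | intermediate
25 | lithium lactone enolate after closure of ring B (not isolated) | CC1=C(O[Li])O[C@]2(CCC(=O)N(C)OC)[C@@H]3CC[C@@H]4C[C@]3(CC4=C)[C@@H](C(=O)OC(C)(C)C)[C@H]12 | intermediate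
26 | lithium hemiaminal alkoxide at C3 after closure of ring A (not isolated) | C[C@@]12C(=O)O[C@]3(CCC1(O[Li])N(C)OC)[C@@H]1CC[C@@H]4C[C@]1(CC4=C)[C@@H](C(=O)OC(C)(C)C)[C@@H]32 | intermediate
27 | pentacyclic C3 ketone tert-butyl ester: 7-tert-butyl ester of 10-hydroxy-3-oxo-20-norgibberell-16-ene-7,19-dioic acid 19,10-lactone | C[C@@]12C(=O)O[C@]3(CCC1=O)[C@@H]1CC[C@@H]4C[C@]1(CC4=C)[C@@H](C(=O)OC(C)(C)C)[C@@H]32 | intermediate
28 | 3β-hydroxy 16-ene tert-butyl ester: 7-tert-butyl ester of 3β,10-dihydroxy-20-norgibberell-16-ene-7,19-dioic acid 19,10-lactone (3-hydroxyl cis to C18) | C[C@@]12C(=O)O[C@]3(CC[C@@H]1O)[C@@H]1CC[C@@H]4C[C@]1(CC4=C)[C@@H](C(=O)OC(C)(C)C)[C@@H]32 | intermediate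
29 | bis(trimethylsilyl) derivative: 3-O-trimethylsilyl ether and C7 trimethylsilyl ester of 30 (not isolated) | C[C@@]12C(=O)O[C@]3(CC[C@@H]1O[Si](C)(C)C)[C@@H]1CC[C@@H]4C[C@]1(CC4=C)[C@@H](C(=O)O[Si](C)(C)C)[C@@H]32 | intermediate
30 | 3β-hydroxy 16-ene acid: 3β,10-dihydroxy-20-norgibberell-16-ene-7,19-dioic acid 19,10-lactone (the 16-ene analogue of the target) | C[C@@]12C(=O)O[C@]3(CC[C@@H]1O)[C@@H]1CC[C@@H]4C[C@]1(CC4=C)[C@@H](C(=O)O)[C@@H]32 | intermediate
31 | target gibberellin: 3β,10,16-trihydroxy-20-norgibberellane-7,19-dioic acid 19,10-lactone (16-hydroxyl exo on the side of C14; C17 methyl endo) | C[C@@]12C(=O)O[C@]3(CC[C@@H]1O)[C@@H]1CC[C@@H]4C[C@]1(C[C@@]4(C)O)[C@@H](C(=O)O)[C@@H]32 | target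

## Count and risks

Total step count: 16. Longest linear sequence: 16 steps (1 → 31); all partners are commercial.

Steps most likely to fail:

Step 13. The two ring closures may not follow one another: the ester enolate may add to the butenolide carbonyl instead of C5, or deprotonation next to the amide may lead to acyl transfer from the butenolide. The fallback separates the events and runs the conjugate addition while the tert-butyl ester is the only acidic site. It sets out from 21: LiN(i-Pr)2 in THF at −78 °C should give, by intramolecular Michael addition and protonation, the ring B lactone acetal F1 (either configuration at C4). Acetal hydrolysis and Pinnick oxidation as in step 11 give the lactone acid F2, and coupling as in step 12 gives the lactone N-methoxy-N-methylamide F3. In F3 the lactone C4–H is the most acidic C–H, so LiN(SiMe3)2 under equilibrating conditions should form the C4 enolate, which closes ring A on the amide. The fallback comes back to the route at 27.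

Step 9. The facial selectivity of the addition to the open-chain ketone may be low or opposite to the Felkin–Anh prediction. The fallback inverts the order in which the two C10 substituents are introduced, so that the same intrinsic bias leads to the other face. It sets out from 14: Grignard reagent 17 converts the amide into the dioxolanylethyl ketone F4. The vinylcerium reagent made from 15 and CeCl3 is then added, and the alkoxide is acylated with 18. The fallback comes back to the route at 20.

Step 10. Ring closure between two hindered alkenes may be slower than catalyst decay, or the metathesis may involve C16=C17. The fallback builds the butenolide by carbonyl chemistry and sets out from 14. MeMgBr gives the methyl ketone F5. Its kinetic enolate (LiN(i-Pr)2, −78 °C) adds to methyl pyruvate and the aldolate is silylated with Me3SiCl to the silyl aldol F6 (both configurations at C4). Addition of the organocerium reagent from 17, followed by an aqueous acid work-up that removes the silyl group and lactonises, gives the α-hydroxy lactone F7. Dehydration with SOCl2 and pyridine, followed by DBU to move any exocyclic alkene into the ring, comes back to the route at 21.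

## Further compounds

F1 | step 13 | ring B lactone acetal (Michael adduct of 21; C4 unassigned) | CC1C(=O)O[C@]2(CCC3OCCO3)[C@@H]3CC[C@@H]4C[C@]3(CC4=C)[C@@H](C(=O)OC(C)(C)C)[C@H]12
F2 | step 13 | ring B lactone acid | CC1C(=O)O[C@]2(CCC(=O)O)[C@@H]3CC[C@@H]4C[C@]3(CC4=C)[C@@H](C(=O)OC(C)(C)C)[C@H]12
F3 | step 13 | ring B lactone N-methoxy-N-methylamide | CC1C(=O)O[C@]2(CCC(=O)N(C)OC)[C@@H]3CC[C@@H]4C[C@]3(CC4=C)[C@@H](C(=O)OC(C)(C)C)[C@H]12
F4 | step 9 | tert-butyl 2-{2-[3-(1,3-dioxolan-2-yl)propanoyl]-6-methylidenebicyclo[3.2.1]octan-1-yl}acetate | O=C(CCC1OCCO1)[C@@H]1CC[C@@H]2C[C@]1(CC2=C)CC(=O)OC(C)(C)C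
F5 | step 10 | tert-butyl 2-(2-acetyl-6-methylidenebicyclo[3.2.1]octan-1-yl)acetate | CC(=O)[C@@H]1CC[C@@H]2C[C@]1(CC2=C)CC(=O)OC(C)(C)C
F6 | step 10 | silyl aldol of F5 with methyl pyruvate (C4 unassigned) | COC(=O)C(C)(O[Si](C)(C)C)CC(=O)[C@@H]1CC[C@@H]2C[C@]1(CC2=C)CC(=O)OC(C)(C)C
F7 | step 10 | α-hydroxy-α-methyl lactone acetal (C4 unassigned) | CC1(O)C[C@@](CCC2OCCO2)([C@@H]2CC[C@@H]3C[C@]2(CC3=C)CC(=O)OC(C)(C)C)OC1=O
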